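The coupling partner went into the epsilon flask at 3.84 times the charge of starting material, so I took the starting material for the limiting reagent, and I was puzzled by where the target stopped.

| flask | starting material | coupling partner | free catalyst | remark | time |
|---|---|---|---|---|---|
| epsilon | 0.50 M | 1.92 M | 27 mM | run made earlier |  |
| midnight | 0.40 M | 1.92 M | 27 mM |  | 8.0 h |
| noon | 0.80 M | 1.92 M | 27 mM |  | 8.0 h |
| winter | 1.5 M | 1.92 M | 27 mM |  | 8.0 h |
| dusk | 3.0 M | 1.92 M | 27 mM |  | 8.0 h |

- epsilon (time / h: target / %, starting material / %): 0.667: 27.1, 0; 2.00: 42.1, 0; 4.00: 45.5, 0.3; 6.00: 44.3, 0; 8.00: 45.8, 0

(scatter of a reading: 0.5 percentage points)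

- "hardly changes" means that all values lie within two and a half points (for a concentration: within two and a half percent of the largest)

- [target] at the end for midnight, noon, winter, dusk, in this order
- the shape of the row from first to last (rises all the way / rises, then falls / hardly changes / falls all the way / falls, then rises)

Two things in the epsilon run did not seem to go together. At 0.667 h the starting material read 0%, yet the target read 27.1% and went on rising, so the starting material had passed into something I could not read. The last 3 readings then average 45.2%, which is 0.226 M of target. If each target takes one partner, that is 11.8% of the partner charge, so the rise stopped with the partner's charge far from used up by the target.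

I therefore stopped looking at charges and timed the stopping. The gap to the plateau was 18 percentage points at the first reading, which gives a stopping half-time, the time in which the gap to the plateau halves, of 0.505 h. This predicts a gap of 2.9 points at 2.00 h, and the readings show 3.1 points. If the half-time read in epsilon carried over to the asked flasks, their 8.0 h would hold 15.8 such halvings, which leaves 0.00171% of the gap. I therefore expected each end value to be a plateau, not a reading caught in mid-rise.

The forecast gave 0.184 M, 0.357 M, 0.635 M and 1.12 M, a row that rises all the way, on the ground that “the yield is then set by the partner concentration”.

The flasks gave 0.189 M, 0.314 M, 0.444 M and 0.569 M, a row that rises all the way, with dusk at half the forecast value. Dusk ended with 19.0% of the starting material charged as target and 80.5% as open intermediate, and 0% of its own charge of coupling partner was left.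

    coupling partner + catalyst intermediate → free catalyst + target (k = 0.00860 M⁻¹ s⁻¹)
    coupling partner → decomposed reagent (k = 3.30 × 10⁻⁴ s⁻¹)
    free catalyst + open intermediate ⇌ catalyst intermediate (K = 0.790 M⁻¹, k = 0.0360 M⁻¹ s⁻¹)
    starting material + free catalyst → free catalyst + open intermediate (k = 0.220 M⁻¹ s⁻¹)

Counting halvings to 4.00 h gives 7.92, which leaves 0.413% of the gap. Midnight then held 0.526% of its own charge of coupling partner, and its target stood at 47.0% of the starting material charged then and 47.2% at 8.00 h. In dusk the target stood at 18.9% at 4.00 h and 19.0% at 8.00 h, and a run ten times as long changes it by at most 0%.

(The earlier runs and the new flask are simulated on assumed constants; noise was put on by code.)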